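## Retrosynthetic overview

1. The target comes from methyl ester 41 by esterase hydrolysis. Ester 41 comes from δ-hydroxy ketone 40 by cyclodehydration, which closes the dihydropyran as the last ring.
2. C14 and C15 come from face-selective hydrogenation of dienoate 38. Ring A comes from a reductive aldol plus dehydration. Ring B comes from a carbonylative Stille coupling and Nazarov cyclisation on the enol triflate of the seven-membered ring.
3. The piperidine and quaternary C8 come from an intramolecular Mannich reaction of a β-keto lactone. Its amine arm is released by ozonolysis of an isopropylcyclohexene, which is a latent C2 ketone and C7 aldehyde.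
4. The seven-membered ring comes from an acrolein aldol and ring-closing metathesis on spirolactone 16. Quaternary C5 comes from lipase differentiation of diol 9. C6 comes from an organocatalytic Diels–Alder reaction.
5. Order of ring formation: cyclohexene (sacrificial), γ-lactone (sacrificial), seven-membered ring, piperidine, ring B, ring A, dihydropyran.

Labels used:
- N–C1H2–C8 and N–C7H2–C6.
- C5 is the spiro carbon, carrying C21H2–O and C4H2–C3H=C2(iPr).
- Seven-membered ring: C5-C6-C12-C11-C10=C9-C8.
- Ring A: C8-C9-C15-C14-C13.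
- Ring B: C9-C10-C17-C16-C15.
- C22 is the carboxyl carbon.
- The "lower face" is the face of ring A that carries C1. The "upper face" carries C5.

## Route

Step 1
Reactants: 1 pent-1-en-4-yne
Product: 2 (E)-2-(penta-1,4-dien-1-yl)-4,4,5,5-tetramethyl-1,3,2-dioxaborolane
Conditions: pinacolborane (1.05 equiv), Cp2Zr(H)Cl (5 mol %), Et3N (5 mol %), neat, 60 °C
Reagents that add atoms: pinacolborane, [H]B1OC(C)(C)C(C)(C)O1
Why: Zirconium-catalysed syn hydroboration takes the terminal alkyne far faster than the terminal alkene and gives only the (E)-alkenylboronate.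

Step 2
Reactants: 2 (E)-pentadienyl boronate; 3 2-bromo-3-methylbut-1-ene
Product: 4 (3E)-2-isopropylhepta-1,3,6-triene
Conditions: Pd(PPh3)4 (3 mol %), K3PO4 (3 equiv, aq.), THF, 50 °C
Reagents that add atoms: none
Why: Suzuki–Miyaura coupling joins the two sp2 carbons (C7–C2) with retention of the E geometry and leaves the skipped terminal alkene alone.

Step 3
Reactants: 4 triene; 5 acrolein
Product: 6 (1S,2R)-2-allyl-4-isopropylcyclohex-3-ene-1-carbaldehyde (cis, endo adduct)
Conditions: (5R)-5-benzyl-2,2,3-trimethylimidazolidin-4-one hydrochloride (20 mol %), MeCN/H2O 95:5, 0 °C to rt; minor exo isomer removed by chromatography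
Reagents that add atoms: none
Why: In this iminium-catalysed asymmetric Diels–Alder reaction both diene substituents direct the same ortho/para regiochemistry, and the shielded face of the acrolein iminium ion together with endo approach sets C6 (R) as the first stereocentre.

Step 4
Reactants: 6 Diels–Alder aldehyde; 7 formaldehyde
Product: 9 [(2R)-2-allyl-4-isopropylcyclohex-3-ene-1,1-diyl]dimethanol, via hydroxymethyl aldehyde 8 (not isolated)
Conditions: 37 % aq. CH2O (5 equiv), KOH (1.5 equiv), MeOH/H2O, 0 to 50 °C
Reagents that add atoms: none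
Why: The Tollens sequence (crossed aldol, then crossed Cannizzaro reduction) makes C5 fully substituted, and C6 is not acidic so it keeps its configuration.

Step 5
Reactants: 9 diol
Product: 10 [(1R,2R)-2-allyl-1-(hydroxymethyl)-4-isopropylcyclohex-3-en-1-yl]methyl acetate (CH2OAc trans to allyl, free CH2OH cis to allyl)
Conditions: lipase from Burkholderia cepacia (immobilised), vinyl acetate (3 equiv), MTBE, 30 °C, stopped at monoacylation
Reagents that add atoms: vinyl acetate, C=COC(C)=O
Why: The lipase (a serine hydrolase) carries out an irreversible transesterification on only the more open of the two diastereotopic CH2OH groups (trans to allyl), which sets the quaternary stereocentre C5, and any (6S)-diol left from step 3 ends up as a separable diastereomer.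

Step 6
Reactants: 10 monoacetate
Product: 11 [(1S,2R)-2-allyl-1-formyl-4-isopropylcyclohex-3-en-1-yl]methyl acetate
Conditions: Dess–Martin periodinane (1.2 equiv), CH2Cl2, 0 °C to rt
Reagents that add atoms: none
Why: Dess–Martin oxidation of the neopentyl alcohol gives an aldehyde (C8) that has no α-hydrogen, so it can neither epimerise nor eliminate.

Step 7
Reactants: 11 aldehyde; 12 (methoxymethyl)triphenylphosphonium chloride
Product: 13 [(1R,2R)-2-allyl-4-isopropyl-1-(2-methoxyvinyl)cyclohex-3-en-1-yl]methyl acetate (E/Z mixture)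
Conditions: 12 (1.5 equiv), NaN(SiMe3)2 (1.45 equiv), THF, −78 to 0 °C
Reagents that add atoms: none
Why: Wittig methoxymethylenation adds C13, and the ylide is preformed without excess base so that the acetate survives.

Step 8
Reactants: 13 enol ether acetate
Product: 15 (5S,6R)-6-allyl-8-isopropyl-2-oxaspiro[4.5]dec-7-en-3-ol (lactol, anomers), via hydroxy enol ether 14 (not isolated)
Conditions: K2CO3 (0.2 equiv), MeOH, rt; then 1 M HCl, THF, rt
Reagents that add atoms: water, O
Why: Zemplén-type deacetylation followed by enol ether hydrolysis frees the C13 aldehyde, which is trapped at once by the C21 hydroxyl as the five-membered lactol.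

Step 9
Reactants: 15 lactol
Product: 16 (5S,6R)-6-allyl-8-isopropyl-2-oxaspiro[4.5]dec-7-en-3-one (spirolactone, CH2C=O arm cis to allyl)
Conditions: Dess–Martin periodinane (1.3 equiv), CH2Cl2, rt
Reagents that add atoms: none
Why: Lactol oxidation gives a γ-lactone that masks C21–OH and C13, activates C8, and ties C13 and C21 to the same side.

Step 10
Reactants: 16 spirolactone; 5 acrolein
Product: 17 α-(1-hydroxyallyl) spirolactone (new C8–C9 bond, mixture at C8 and C9)
Conditions: LiN(iPr)2 (1.1 equiv), THF, −78 °C; acrolein (1.3 equiv); AcOH quench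
Reagents that add atoms: none
Why: In this aldol addition the lactone lithium enolate adds 1,2 to acrolein, and both new centres are erased or equilibrated in step 12.

Step 11
Reactants: 17 aldol adduct
Product: 18 tricyclic allylic alcohol (cycloheptene C10=C11 fused to lactone and cyclohexene, C9–OH)
Conditions: second-generation Grubbs catalyst RuCl2(=CHPh)(PCy3)(SIMes) (5 mol %), CH2Cl2 (2 mM), reflux
Reagents that add atoms: none
Why: Ring-closing metathesis of the two monosubstituted alkenes closes the seven-membered ring, and the trisubstituted ring alkene takes no part.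

Step 12
Reactants: 18 allylic alcohol
Product: 19 cycloheptenone β-keto lactone (C9=O, C10=C11)
Conditions: Dess–Martin periodinane (1.3 equiv), CH2Cl2, rt
Reagents that add atoms: none
Why: Oxidation to the β-keto lactone makes C8 configurationally labile, so all aldol diastereomers converge.

Step 13
Reactants: 19 enone
Product: 20 saturated β-keto lactone (C9=O, C8–H, isopropylcyclohexene intact)
Conditions: H2 (1 atm), RhCl(PPh3)3 (10 mol %), benzene/EtOH 1:1, rt
Reagents that add atoms: none
Why: Homogeneous hydrogenation reduces the unhindered cis-disubstituted alkene and does not touch the trisubstituted C2=C7 alkene.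

Step 14
Reactants: 20 β-keto lactone
Product: 22 keto aldehyde (C2 isopropyl ketone, C7 aldehyde on C6), via ozonide 21 (not isolated)
Conditions: O3, CH2Cl2, −78 °C (Sudan red 7B end point); Me2S, −78 °C to rt
Reagents that add atoms: ozone, [O-][O+]=O
Why: Ozonolysis of the only remaining alkene unmasks the C4–C3–C2(=O)iPr chain and the C7 aldehyde, which stay cis on the seven-membered ring because they came from one ring.

Step 15
Reactants: 22 keto aldehyde; 23 methylamine; 7 formaldehyde
Product: 25 bridged amino keto lactone (3-azabicyclo[4.3.1]decane core, C8 quaternary, N–CH3), via secondary amine 24 (not isolated)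
Conditions: MeNH2 (1.05 equiv, THF), AcOH, NaBH(OAc)3, ClCH2CH2Cl, 0 °C; then 37 % aq. CH2O (1.5 equiv), EtOH, 40 °C
Reagents that add atoms: none
Why: Aldehyde-selective reductive amination is followed by an intramolecular Mannich reaction of the β-keto lactone enol on the N-methyliminium ion, and the C7 tether can deliver C1 only to the face of C8 cis to C4, which sets C8 and closes the piperidine.

Step 16
Reactants: 25 bridged amino keto lactone
Product: 26 C2 ethylene ketal of 25
Conditions: HOCH2CH2OH (5 equiv), p-TsOH·H2O (1.2 equiv), benzene, Dean–Stark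
Reagents that add atoms: ethylene glycol, OCCO
Why: Ketalisation takes the isopropyl ketone, whereas the C9 ketone is flanked by quaternary C8 and is too hindered to react.

Step 17
Reactants: 26 ketal
Product: 27 enol triflate (C9(OTf)=C10H)
Conditions: KN(SiMe3)2 (1.2 equiv), THF, −78 °C; PhNTf2 (1.3 equiv), −78 to 0 °C
Reagents that add atoms: N-phenylbis(trifluoromethanesulfonimide), O=S(=O)(N(c1ccccc1)S(=O)(=O)C(F)(F)F)C(F)(F)F
Why: Enolate O-triflation is regiospecific because C10 carries the only enolisable hydrogens in the molecule.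

Step 18
Reactants: 27 enol triflate lactone
Product: 28 lactol (C13H(OH)–O–C21, anomers)
Conditions: iBu2AlH (1.2 equiv), CH2Cl2, −78 °C; aq. potassium sodium tartrate
Reagents that add atoms: none
Why: Partial reduction of the γ-lactone stops at the aluminium hemiacetal at low temperature, and the triflate, ketal and amine are inert.

Step 19
Reactants: 28 lactol; 29 methyl (triphenylphosphoranylidene)acetate
Product: 30 hydroxy (E)-enoate (C8–C13H=C14H–CO2Me, free C21H2OH)
Conditions: 29 (3 equiv), toluene, 90 °C; used at once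
Reagents that add atoms: none
Why: The Wittig reaction of the stabilised ylide with the open hydroxy aldehyde form brings in C14 and C22 under neutral conditions, which hold back oxa-Michael reclosure.

Step 20
Reactants: 30 hydroxy enoate
Product: 31 C21 tert-butyldiphenylsilyl ether of 30
Conditions: TBDPSCl (1.5 equiv), imidazole (3 equiv), DMAP (0.1 equiv), DMF, 40 °C
Reagents that add atoms: tert-butylchlorodiphenylsilane, CC(C)(C)[Si](Cl)(c1ccccc1)c1ccccc1
Why: Silylation blocks the alcohol against conjugate addition and gives an acid-robust ether for the next steps.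

Step 21
Reactants: 31 enol triflate; 32 tributyl(vinyl)stannane; 33 carbon monoxide
Product: 34 cross-conjugated dienone (C10H=C9–C15(=O)–C16H=C17H2)
Conditions: CO (1 atm), Pd(PPh3)4 (10 mol %), LiCl (3 equiv), THF, 60 °C
Reagents that add atoms: none
Why: In the carbonylative Stille coupling, oxidative addition of zerovalent palladium to the triflate, CO insertion and vinyl transfer install C15, C16 and C17 in one operation.

Step 22
Reactants: 34 dienone
Product: 36 ring B cyclopentenone with free C2 ketone (C15=O conjugated to tetrasubstituted C9=C10), via ketal cyclopentenone 35 (not isolated)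
Conditions: CF3SO3H (5 equiv), CH2Cl2, 0 °C; then H2O/THF, rt
Reagents that add atoms: water, O
Why: Nazarov 4π-electrocyclisation forms C10–C17, proton loss from C10 places the alkene in the most substituted position, and the aqueous acid then removes the ketal that is no longer needed.

Step 23
Reactants: 36 keto enoate
Product: 37 ring A β-hydroxy ester (C13H2–C14H(CO2Me)–C15(OH), mixture at C14 and C15)
Conditions: [(Ph3P)CuH]6 (0.4 equiv), toluene, −40 °C to rt; aq. NH4Cl
Reagents that add atoms: none
Why: In this reductive aldol cyclisation, copper hydride adds to C13 of the enoate and the copper enolate closes the five-membered ring on the C15 ketone, while the tetrasubstituted enone alkene is too hindered to react.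

Step 24
Reactants: 37 β-hydroxy ester
Product: 38 fully substituted dienoate (MeO2C–C14=C15–C9=C10)
Conditions: SOCl2 (2 equiv), pyridine, 0 °C
Reagents that add atoms: none
Why: Dehydration of the tertiary allylic β-hydroxy ester runs towards C14 because that gives the conjugated dienoate.

Step 25
Reactants: 38 dienoate
Product: 39 saturated methyl ester (H14 and H15 both on the lower face, C9=C10 kept)
Conditions: H2 (60 bar), [Ir(cod)(PCy3)(py)][B(3,5-(CF3)2C6H3)4] (15 mol %), CH2Cl2, rt, amine pre-protonated with CF3CO2H
Reagents that add atoms: none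
Why: Iridium-catalysed syn hydrogenation takes only the ester-activated C14=C15 bond from the lower face (the upper face is closed by C5 and C21), which sets C14 and C15 together and pushes CO2Me to the upper face.

Step 26
Reactants: 39 silyl ether
Product: 40 δ-hydroxy ketone (C21H2OH and C2 ketone, in equilibrium with its cyclic hemiketal)
Conditions: Bu4NF (1.5 equiv), AcOH (1.5 equiv), THF, rt
Reagents that add atoms: none
Why: Buffered fluoride desilylation frees C21–OH without base strong enough to epimerise C14.

Step 27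
Reactants: 40 δ-hydroxy ketone
Product: 41 methyl ester of the target (6-isopropyl-3,4-dihydro-2H-pyran closed)
Conditions: p-TsOH·H2O (1.15 equiv), 4 Å molecular sieves, benzene, reflux
Reagents that add atoms: none
Why: Acid-catalysed cyclodehydration goes through the six-membered hemiketal and its oxocarbenium ion, which loses a ring proton from C3 to give the endocyclic enol ether, more stable than the exocyclic isopropylidene isomer, and no stereocentre is touched.

Step 28
Reactants: 41 methyl ester
Product: 42 target acid CNP0237695.1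
Conditions: pig liver esterase, phosphate buffer pH 7.5/acetone 9:1, 30 °C; isolated at the isoelectric point
Reagents that add atoms: water, O
Why: Carboxylesterase (hydrolase) cleavage of the methyl ester at neutral pH spares the acid-labile enol ether and the contra-thermodynamic, base-sensitive C14 centre.

## Compound list

1 | pent-1-en-4-yne | C=CCC#C | starting material
2 | (E)-2-(penta-1,4-dien-1-yl)-4,4,5,5-tetramethyl-1,3,2-dioxaborolane | C=CC/C=C/B1OC(C)(C)C(C)(C)O1 | intermediate
3 | 2-bromo-3-methylbut-1-ene | C=C(Br)C(C)C | starting material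
4 | (3E)-2-isopropylhepta-1,3,6-triene | C=CC/C=C/C(=C)C(C)C | intermediate
5 | acrolein | C=CC=O | starting material
6 | (1S,2R)-2-allyl-4-isopropylcyclohex-3-ene-1-carbaldehyde | CC(C)C1=C[C@@H](CC=C)[C@@H](C=O)CC1 | intermediate
7 | formaldehyde | C=O | starting material
8 | (1S,2R)-2-allyl-1-(hydroxymethyl)-4-isopropylcyclohex-3-ene-1-carbaldehyde | CC(C)C1=C[C@@H](CC=C)[C@](C=O)(CO)CC1 | intermediate
9 | [(2R)-2-allyl-4-isopropylcyclohex-3-ene-1,1-diyl]dimethanol | CC(C)C1=C[C@@H](CC=C)C(CO)(CO)CC1 | intermediate
10 | [(1R,2R)-2-allyl-1-(hydroxymethyl)-4-isopropylcyclohex-3-en-1-yl]methyl acetate | CC(C)C1=C[C@@H](CC=C)[C@](CO)(COC(C)=O)CC1 | intermediate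
11 | [(1S,2R)-2-allyl-1-formyl-4-isopropylcyclohex-3-en-1-yl]methyl acetate | CC(C)C1=C[C@@H](CC=C)[C@](C=O)(COC(C)=O)CC1 | intermediate
12 | (methoxymethyl)triphenylphosphonium chloride | COC[P+](c1ccccc1)(c1ccccc1)c1ccccc1.[Cl-] | starting material
13 | [(1R,2R)-2-allyl-4-isopropyl-1-(2-methoxyvinyl)cyclohex-3-en-1-yl]methyl acetate (E/Z) | CC(C)C1=C[C@@H](CC=C)[C@](C=COC)(COC(C)=O)CC1 | intermediate
14 | [(1R,2R)-2-allyl-4-isopropyl-1-(2-methoxyvinyl)cyclohex-3-en-1-yl]methanol (E/Z) | CC(C)C1=C[C@@H](CC=C)[C@](C=COC)(CO)CC1 | intermediate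
15 | (5S,6R)-6-allyl-8-isopropyl-2-oxaspiro[4.5]dec-7-en-3-ol (anomers) | CC(C)C1=C[C@@H](CC=C)[C@@]2(CC(O)OC2)CC1 | intermediate
16 | (5S,6R)-6-allyl-8-isopropyl-2-oxaspiro[4.5]dec-7-en-3-one | CC(C)C1=C[C@@H](CC=C)[C@@]2(CC(=O)OC2)CC1 | intermediate
17 | 4-(1-hydroxyallyl) derivative of 16 (mixture at C8 and C9) | CC(C)C1=C[C@@H](CC=C)[C@@]2(C(C(O)C=C)C(=O)OC2)CC1 | intermediate
18 | lactone/cycloheptene/cyclohexene tricycle, C9–OH, C10=C11 (mixture at C8 and C9) | CC(C)C1=C[C@H]2CC=CC(O)C3C(=O)OC[C@@]32CC1 | intermediate
19 | tricyclic β-keto lactone, C9=O, C10=C11 (C8 labile) | CC(C)C1=C[C@H]2CC=CC(=O)C3C(=O)OC[C@@]32CC1 | intermediate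
20 | tricyclic β-keto lactone, C9=O, saturated seven-membered ring (cis-fused lactone drawn, C8 labile) | CC(C)C1=C[C@H]2CCCC(=O)[C@@H]3C(=O)OC[C@@]32CC1 | intermediate
21 | secondary ozonide of 20 (1,2,4-trioxolane across C2 and C7) | CC(C)C12OOC(O1)[C@H]3CCCC(=O)[C@@H]4C(=O)OC[C@@]43CC2 | intermediate
22 | bicyclic β-keto lactone with C6–CHO and C5–CH2CH2C(=O)iPr | CC(C)C(=O)CC[C@]12COC(=O)[C@H]1C(=O)CCC[C@@H]2C=O | intermediate
23 | methylamine | CN | starting material
24 | C7 N-methylaminomethyl analogue of 22 | CC(C)C(=O)CC[C@]12COC(=O)[C@H]1C(=O)CCC[C@@H]2CNC | intermediate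
25 | bridged N-methylpiperidine keto lactone (C8 quaternary, C9=O, C2=O) | CC(C)C(=O)CC[C@]12COC(=O)[C@]13CN(C)C[C@H]2CCCC3=O | intermediate
26 | C2 ethylene ketal of 25 | CC(C)C1(OCCO1)CC[C@]23COC(=O)[C@]24CN(C)C[C@H]3CCCC4=O | intermediate
27 | C9 enol triflate of 26 | CC(C)C1(OCCO1)CC[C@]23COC(=O)[C@]24CN(C)C[C@H]3CCC=C4OS(=O)(=O)C(F)(F)F | intermediate
28 | C13 lactol of 27 (anomers) | CC(C)C1(OCCO1)CC[C@]23COC(O)[C@]24CN(C)C[C@H]3CCC=C4OS(=O)(=O)C(F)(F)F | intermediate
29 | methyl (triphenylphosphoranylidene)acetate | COC(=O)C=P(c1ccccc1)(c1ccccc1)c1ccccc1 | starting material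
30 | azabicyclic enol triflate with C8 (E)-CH=CHCO2Me and C5 CH2OH | CC(C)C1(OCCO1)CC[C@]2(CO)[C@]3(/C=C/C(=O)OC)CN(C)C[C@H]2CCC=C3OS(=O)(=O)C(F)(F)F | intermediate
31 | C21 TBDPS ether of 30 | CC(C)C1(OCCO1)CC[C@]2(CO[Si](c5ccccc5)(c5ccccc5)C(C)(C)C)[C@]3(/C=C/C(=O)OC)CN(C)C[C@H]2CCC=C3OS(=O)(=O)C(F)(F)F | intermediate
32 | tributyl(vinyl)stannane | C=C[Sn](CCCC)(CCCC)CCCC | starting material
33 | carbon monoxide | [C-]#[O+] | starting material
34 | C9 acryloyl dienone | CC(C)C1(OCCO1)CC[C@]2(CO[Si](c5ccccc5)(c5ccccc5)C(C)(C)C)[C@]3(/C=C/C(=O)OC)CN(C)C[C@H]2CCC=C3C(=O)C=C | intermediate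
35 | ring B cyclopentenone, C2 ketal still in place | CC(C)C1(OCCO1)CC[C@]2(CO[Si](c5ccccc5)(c5ccccc5)C(C)(C)C)[C@]3(/C=C/C(=O)OC)CN(C)C[C@H]2CCC4=C3C(=O)CC4 | intermediate
36 | ring B cyclopentenone, free C2 ketone | CC(C)C(=O)CC[C@]2(CO[Si](c5ccccc5)(c5ccccc5)C(C)(C)C)[C@]3(/C=C/C(=O)OC)CN(C)C[C@H]2CCC4=C3C(=O)CC4 | intermediate
37 | ring A β-hydroxy ester (mixture at C14 and C15) | CC(C)C(=O)CC[C@@]2(CO[Si](c5ccccc5)(c5ccccc5)C(C)(C)C)[C@@H]1CCC3=C4C(O)(CC3)C(C(=O)OC)C[C@@]42CN(C)C1 | intermediate
38 | dienoate (C14=C15, C9=C10) | CC(C)C(=O)CC[C@@]2(CO[Si](c5ccccc5)(c5ccccc5)C(C)(C)C)[C@@H]1CCC3=C4C(CC3)=C(C(=O)OC)C[C@@]42CN(C)C1 | intermediate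
39 | saturated methyl ester, C21 TBDPS ether | CC(C)C(=O)CC[C@@]2(CO[Si](c5ccccc5)(c5ccccc5)C(C)(C)C)[C@@H]1CCC3=C4[C@H](CC3)[C@H](C(=O)OC)C[C@@]42CN(C)C1 | intermediate
40 | δ-hydroxy ketone methyl ester (open form drawn) | CC(C)C(=O)CC[C@@]2(CO)[C@@H]1CCC3=C4[C@H](CC3)[C@H](C(=O)OC)C[C@@]42CN(C)C1 | intermediate
41 | methyl ester of the target | CC(C)C1=CC[C@@]2(CO1)[C@@H]1CCC3=C4[C@H](CC3)[C@H](C(=O)OC)C[C@@]42CN(C)C1 | intermediate
42 | CNP0237695.1 | CC(C)C1=CC[C@@]2(CO1)[C@@H]1CCC3=C4[C@H](CC3)[C@H](C(=O)O)C[C@@]42CN(C)C1 | target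

## Step count and risks

Total step count: 28. Longest linear sequence: 28 (from 1).

**Step 5.** The lipase may not separate the two CH2OH groups well enough. The fallback drops the diol and lets the ring control C5.
- It sets out from 6. The formaldehyde aldol is stopped at 8 (37 % aq. CH2O, catalytic DBU, THF, rt), where formaldehyde enters anti to the allyl group.
- The alcohol is capped with Et3SiCl and imidazole to give the silyl-protected hydroxymethyl aldehyde F1.
- Methoxymethylenation as in step 7 gives the silylated enol ether F2.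
- 1 M HCl in THF removes the silyl group and the enol ether together, and the route is rejoined at lactol 15.

**Step 15.** This is a ring-closing Mannich reaction that builds C8 next to quaternary C5, after an epimerisable aldehyde. The fallback makes the C8–C1 bond first and closes the ring through nitrogen afterwards.
- It sets out from 20. An intermolecular Mannich reaction with N-benzylmethylamine and aqueous CH2O in EtOH, whose face is controlled by the cis-fused lactone, gives the benzylmethylaminomethyl keto lactone F3.
- Ozonolysis of its CF3CO2H salt followed by Me2S gives the amino keto aldehyde F4.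
- H2 over Pd(OH)2 on carbon in MeOH removes the benzyl group and reduces the cyclic iminium ion formed with the C7 aldehyde. The route is rejoined at 25.

**Step 25.** This is a selective hydrogenation of one of two tetrasubstituted alkenes. The fallback ties the ester to C21 so that the upper face is closed by a ring.
- It sets out from 38. Bu4NF and AcOH give the hydroxy dienoate F5.
- Catalytic Ti(OiPr)4 in refluxing toluene, with distillation of methanol, gives the seven-membered dienoate lactone F6.
- Hydrogenation with the same iridium catalyst can then come only from the lower face and gives the saturated lactone F7, in which C14 is locked.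
- K2CO3 in MeOH at 0 °C opens the lactone, and the route is rejoined at 40.

## Further compounds

F1 | step 5 | (1S,2R)-2-allyl-4-isopropyl-1-[(triethylsilyloxy)methyl]cyclohex-3-ene-1-carbaldehyde | CC(C)C1=C[C@@H](CC=C)[C@](C=O)(CO[Si](CC)(CC)CC)CC1
F2 | step 5 | triethylsilyl ether of 14 (E/Z) | CC(C)C1=C[C@@H](CC=C)[C@](C=COC)(CO[Si](CC)(CC)CC)CC1
F3 | step 15 | C8 (N-benzyl-N-methylaminomethyl) derivative of 20 | CC(C)C1=C[C@H]2CCCC(=O)[C@]3(CN(C)Cc4ccccc4)C(=O)OC[C@@]32CC1
F4 | step 15 | C8 (N-benzyl-N-methylaminomethyl) derivative of 22 | CC(C)C(=O)CC[C@]12COC(=O)[C@@]1(CN(C)Cc3ccccc3)C(=O)CCC[C@@H]2C=O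
F5 | step 25 | C21 alcohol of dienoate 38 | CC(C)C(=O)CC[C@@]2(CO)[C@@H]1CCC3=C4C(CC3)=C(C(=O)OC)C[C@@]42CN(C)C1
F6 | step 25 | seven-membered C21–O–C22 lactone of the dienoate | CC(C)C(=O)CC[C@]12COC(=O)C3=C4CCC5=C4[C@@]1(C3)CN(C)C[C@H]2CC5
F7 | step 25 | saturated seven-membered lactone (H14 and H15 on the lower face) | CC(C)C(=O)CC[C@]12COC(=O)[C@H]3[C@H]4CCC5=C4[C@@]1(C3)CN(C)C[C@H]2CC5
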